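**Retrosynthetic overview**
- The target comes from its 4-O-benzyl ether 19 (target locants, see remark); the oxirane of 19 is closed last, by the C5 alkoxide displacing the C4 oxygen of a C3/C4 cyclic sulfate with inversion at C4, so 19 traces back to the cis-3,4-diol 15.
- The carbocycle (formed first, oxirane second) is closed at C3–C4 by an SmI2 pinacol cyclisation of the acyclic 1,6-dialdehyde 14, which sets C3 and C4 together.
- Enabling feature: the carbinol carbon C3 and the oxirane CH carbon C4 are adjacent oxygen-bearing ring carbons lying between the oxygenated C2 and the oxygenated quaternary C5. The anti C3–OH/oxirane pair is therefore a cis-diol inverted at C4, i.e. a pinacol retron.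
- 14 comes from ozonolysis of the 1,7-diene 13. Its quaternary C5 is set by a chelation-controlled hydroxymethylation of the vinyl ketone 7.
- 7 comes from zinc fragmentation of a 6-iodo-D-glucoside; C2, C3 and C4 of D-glucose become C6, C1 and C2 of the target.

Key step: step 13

Remark: locants C1–C7 in the text are those of the target carbocycle (C1 and C6 = acetoxy carbons, C1 next to the diol; C2 and C3 = carbinol carbons, C3 next to the oxirane; C4 = oxirane CH; C5 = quaternary oxirane carbon; C7 = CH2OBz carbon). Compound 1 is a commercial material.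

Step 1
Reactants: 1 methyl 4,6-O-[(R)-benzylidene]-α-D-glucopyranoside
Product: 2 methyl 4,6-O-[(R)-benzylidene]-2,3-bis-O-(4-methoxybenzyl)-α-D-glucopyranoside
Conditions: NaH, 4-methoxybenzyl chloride, Bu4NI (cat.), DMF, 0 °C → rt
Reagents that add atoms: 4-methoxybenzyl chloride COc1ccc(CCl)cc1
Why: Williamson etherification of the two secondary alkoxides; the acetal is base-stable and no stereocentre is touched.

Step 2
Reactants: 2 methyl 4,6-O-[(R)-benzylidene]-2,3-bis-O-(4-methoxybenzyl)-α-D-glucopyranoside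
Product: 3 methyl 4-O-benzyl-2,3-bis-O-(4-methoxybenzyl)-α-D-glucopyranoside
Conditions: BH3·THF, Cu(OTf)2 (cat.), CH2Cl2, rt
Reagents that add atoms: none
Why: Lewis-acid-catalysed regioselective reductive opening of the benzylidene acetal, in which the activated borane binds the more accessible O-6, the C–O6 bond breaks and hydride reduces the O-4 oxocarbenium ion, so benzyl stays on O-4 and O-6 is freed.

Step 3
Reactants: 3 methyl 4-O-benzyl-2,3-bis-O-(4-methoxybenzyl)-α-D-glucopyranoside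
Product: 4 methyl 4-O-benzyl-6-deoxy-6-iodo-2,3-bis-O-(4-methoxybenzyl)-α-D-glucopyranoside
Conditions: I2, PPh3, imidazole, toluene, 70 °C
Reagents that add atoms: iodine II
Why: Garegg–Samuelsson (Appel-type) iodination, an SN2 displacement of the primary alkoxyphosphonium ion by iodide.

Step 4
Reactants: 4 methyl 4-O-benzyl-6-deoxy-6-iodo-2,3-bis-O-(4-methoxybenzyl)-α-D-glucopyranoside
Product: 5 (2R,3S,4R)-4-(benzyloxy)-2,3-bis[(4-methoxybenzyl)oxy]hex-5-enal
Conditions: Zn (activated dust), THF/H2O (9:1), sonication, 40 °C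
Reagents that add atoms: none
Why: Bernet–Vasella reductive fragmentation, in which zinc inserts into the C–I bond and β-elimination of the ring oxygen opens the pyranoside to the 5-enal with loss of methanol, leaving the three glucose stereocentres untouched.

Step 5
Reactants: 5 (2R,3S,4R)-4-(benzyloxy)-2,3-bis[(4-methoxybenzyl)oxy]hex-5-enal
Product: 6 (4S,5S,6R)-6-(benzyloxy)-4,5-bis[(4-methoxybenzyl)oxy]octa-1,7-dien-3-ol (both C3 epimers)
Conditions: CH2=CHMgBr, THF, −78 °C
Reagents that add atoms: vinylmagnesium bromide C=C[Mg]Br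
Why: Grignard 1,2-addition to the aldehyde; the new carbinol centre needs no control because it is oxidised in the next step.

Step 6
Reactants: 6 (4S,5S,6R)-6-(benzyloxy)-4,5-bis[(4-methoxybenzyl)oxy]octa-1,7-dien-3-ol
Product: 7 (4R,5S,6R)-6-(benzyloxy)-4,5-bis[(4-methoxybenzyl)oxy]octa-1,7-dien-3-one
Conditions: Dess–Martin periodinane, NaHCO3, CH2Cl2, 0 °C → rt
Reagents that add atoms: none
Why: Dess–Martin oxidation of the secondary allylic alcohol under buffered conditions should give the vinyl ketone without epimerising the α-alkoxy centre.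

Step 7
Reactants: 7 (4R,5S,6R)-6-(benzyloxy)-4,5-bis[(4-methoxybenzyl)oxy]octa-1,7-dien-3-one
Product: 9 (3R,4R,5S,6R)-6-(benzyloxy)-3-(hydroxymethyl)-4,5-bis[(4-methoxybenzyl)oxy]octa-1,7-dien-3-ol, via β-hydroxysilane 8 (not isolated)
Conditions: (i-PrO)Me2SiCH2MgCl, THF, −78 °C; then KF, KHCO3, 30% H2O2, THF/MeOH, rt
Reagents that add atoms: (isopropoxydimethylsilyl)methylmagnesium chloride CC(C)O[Si](C)(C)C[Mg]Cl; hydrogen peroxide OO
Why: Chelation-controlled (Cram-chelate) Grignard 1,2-addition, in which magnesium bridges the ketone oxygen and the α-OPMB oxygen so that the silylmethyl group enters from the face of the α-hydrogen and fixes the tertiary carbinol centre (the future C5), followed by Tamao oxidation of C–Si to C–OH.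

Step 8
Reactants: 9 (3R,4R,5S,6R)-6-(benzyloxy)-3-(hydroxymethyl)-4,5-bis[(4-methoxybenzyl)oxy]octa-1,7-dien-3-ol
Product: 10 [(2R,3R,4S,5R)-5-(benzyloxy)-2-ethenyl-2-hydroxy-3,4-bis[(4-methoxybenzyl)oxy]hept-6-en-1-yl] benzoate
Conditions: BzCl (1.1 equiv), pyridine, CH2Cl2, −20 → 0 °C
Reagents that add atoms: benzoyl chloride O=C(Cl)c1ccccc1
Why: Acyl transfer to the primary hydroxyl only; the tertiary allylic hydroxyl is too hindered to be benzoylated under these conditions.

Step 9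
Reactants: 10 [(2R,3R,4S,5R)-5-(benzyloxy)-2-ethenyl-2-hydroxy-3,4-bis[(4-methoxybenzyl)oxy]hept-6-en-1-yl] benzoate
Product: 11 [(2R,3R,4S,5R)-5-(benzyloxy)-2-ethenyl-3,4-bis[(4-methoxybenzyl)oxy]-2-[(triethylsilyl)oxy]hept-6-en-1-yl] benzoate
Conditions: Et3SiOTf, 2,6-lutidine, CH2Cl2, −78 → 0 °C
Reagents that add atoms: triethylsilyl triflate CC[Si](CC)(CC)OS(=O)(=O)C(F)(F)F
Why: Silylation of the hindered tertiary alcohol with the silyl triflate; the ether later prevents lactol formation in the dialdehyde and steers the pinacol step.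

Step 10
Reactants: 11 [(2R,3R,4S,5R)-5-(benzyloxy)-2-ethenyl-3,4-bis[(4-methoxybenzyl)oxy]-2-[(triethylsilyl)oxy]hept-6-en-1-yl] benzoate
Product: 12 [(2R,3R,4R,5R)-5-(benzyloxy)-2-ethenyl-3,4-dihydroxy-2-[(triethylsilyl)oxy]hept-6-en-1-yl] benzoate
Conditions: DDQ, CH2Cl2/pH 7 buffer (10:1), 0 °C → rt
Reagents that add atoms: none
Why: Oxidative cleavage of the electron-rich 4-methoxybenzyl ethers by DDQ with water trapping the oxocarbenium ions; benzyl ether, silyl ether, benzoate and alkenes are inert.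

Step 11
Reactants: 12 [(2R,3R,4R,5R)-5-(benzyloxy)-2-ethenyl-3,4-dihydroxy-2-[(triethylsilyl)oxy]hept-6-en-1-yl] benzoate
Product: 13 [(2R,3R,4S,5R)-3,4-diacetoxy-5-(benzyloxy)-2-ethenyl-2-[(triethylsilyl)oxy]hept-6-en-1-yl] benzoate
Conditions: Ac2O, pyridine, DMAP (cat.), CH2Cl2, rt
Reagents that add atoms: acetic anhydride CC(=O)OC(C)=O
Why: DMAP-catalysed acetylation of the two secondary hydroxyls installs the C6 and C1 acetates of the target before any base-sensitive stage.

Step 12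
Reactants: 13 [(2R,3R,4S,5R)-3,4-diacetoxy-5-(benzyloxy)-2-ethenyl-2-[(triethylsilyl)oxy]hept-6-en-1-yl] benzoate
Product: 14 [(2R,3R,4R,5S)-3,4-diacetoxy-5-(benzyloxy)-2-formyl-6-oxo-2-[(triethylsilyl)oxy]hexyl] benzoate
Conditions: O3, CH2Cl2, −78 °C; then PPh3, −78 °C → rt; used crude
Reagents that add atoms: ozone [O-][O+]=O
Why: Ozonolysis of both terminal alkenes with reductive work-up (Criegee mechanism) should give the 1,6-dialdehyde, whose C4 aldehyde cannot enolise and whose C3 aldehyde is kept neutral and cold.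

Step 13
Reactants: 14 [(2R,3R,4R,5S)-3,4-diacetoxy-5-(benzyloxy)-2-formyl-6-oxo-2-[(triethylsilyl)oxy]hexyl] benzoate
Product: 15 [(1S,2R,3S,4R,5S,6R)-2,3-diacetoxy-4-(benzyloxy)-5,6-dihydroxy-1-[(triethylsilyl)oxy]cyclohexyl]methyl benzoate
Conditions: SmI2 (3 equiv, 0.1 M in THF), t-BuOH (3 equiv), THF, −78 °C → rt
Reagents that add atoms: none
Why: Two single-electron transfers from SmI2 turn both aldehydes into samarium ketyls, which couple inside a samarium-bridged chelate to form the C3–C4 bond; the closest known reaction type is the SmI2 pinacol carbocyclisation of carbohydrate-derived 1,6-dialdehydes to inositol derivatives. The carbocycle closes in a 6-exo-trig mode (ketyl carbon C3 onto the carbonyl carbon C4 through the C2–C1–C6–C5 tether). The samarium bridge between the two ketyl oxygens forces the new C3 and C4 hydroxyls cis, and each new C–O bond takes the position anti to the oxygen on its neighbour (C2–OBn for C3, C5–OSiEt3 for C4), so both end up on the face opposite to those two substituents. The chair-like transition state keeps the C6, C1 and C2 substituents and the CH2OBz group equatorial, which places the C5 silyl ether axial and leaves only one face of the neopentyl C4 aldehyde open. The step needs coupling to outrun reductive loss of an α-oxygen substituent and attack on the esters, which is secured by ether-type (not acyl) α-substituents, low temperature, a proton source and the absence of HMPA.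

Step 14
Reactants: 15 [(1S,2R,3S,4R,5S,6R)-2,3-diacetoxy-4-(benzyloxy)-5,6-dihydroxy-1-[(triethylsilyl)oxy]cyclohexyl]methyl benzoate
Product: 17 5,6-cyclic sulfate of 15, via cyclic sulfite 16 (not isolated)
Conditions: SOCl2, Et3N, CH2Cl2, 0 °C; then RuCl3 (cat.), NaIO4, MeCN/H2O, 0 °C
Reagents that add atoms: thionyl chloride O=S(Cl)Cl; sodium periodate [Na+].[O-]I(=O)(=O)=O
Why: Cyclic sulfite formation on the cis-diol followed by RuO4-catalysed oxidation (Gao–Sharpless protocol) activates both C–O bonds without touching a stereocentre; the silylated tertiary oxygen cannot take part.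

Step 15
Reactants: 17 5,6-cyclic sulfate of 15
Product: 19 [(1S,2R,3S,4R,5R,6S)-2,3-diacetoxy-4-(benzyloxy)-5-hydroxy-7-oxabicyclo[4.1.0]heptan-1-yl]methyl benzoate, via epoxy sulfate salt 18 (not isolated)
Conditions: Bu4NF (1.1 equiv), THF, −20 → 0 °C; then H2SO4 (cat.), H2O (2 equiv), THF, rt
Reagents that add atoms: none
Why: Fluoride removes the silyl group and the freed axial C5 alkoxide opens the cyclic sulfate at C4 by intramolecular SN2 (3-exo-tet, trans-diaxial) with inversion at C4, giving the oxirane trans to the C3 oxygen; acid-catalysed S–O hydrolysis of the sulfate monoester then frees the C3 hydroxyl with retention.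

Step 16
Reactants: 19 [(1S,2R,3S,4R,5R,6S)-2,3-diacetoxy-4-(benzyloxy)-5-hydroxy-7-oxabicyclo[4.1.0]heptan-1-yl]methyl benzoate
Product: 20 [(1S,2R,3S,4R,5R,6S)-2,3-diacetoxy-4,5-dihydroxy-7-oxabicyclo[4.1.0]heptan-1-yl]methyl benzoate
Conditions: H2 (1 atm), Pd(OH)2/C, EtOAc, rt
Reagents that add atoms: none
Why: Neutral hydrogenolysis of the benzyl ether; the non-benzylic oxirane flanked by oxygenated carbons and the three esters should not be reduced, and no base is present to move the acetates.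

**Compound list**
1 | methyl 4,6-O-[(R)-benzylidene]-α-D-glucopyranoside | CO[C@H]1O[C@@H]2CO[C@@H](c3ccccc3)O[C@H]2[C@H](O)[C@H]1O | starting material
2 | methyl 4,6-O-[(R)-benzylidene]-2,3-bis-O-(4-methoxybenzyl)-α-D-glucopyranoside | CO[C@H]1O[C@@H]2CO[C@@H](c3ccccc3)O[C@H]2[C@H](OCc2ccc(OC)cc2)[C@H]1OCc1ccc(OC)cc1 | intermediate
3 | methyl 4-O-benzyl-2,3-bis-O-(4-methoxybenzyl)-α-D-glucopyranoside | CO[C@H]1O[C@H](CO)[C@@H](OCc2ccccc2)[C@H](OCc2ccc(OC)cc2)[C@H]1OCc1ccc(OC)cc1 | intermediate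
4 | methyl 4-O-benzyl-6-deoxy-6-iodo-2,3-bis-O-(4-methoxybenzyl)-α-D-glucopyranoside | CO[C@H]1O[C@H](CI)[C@@H](OCc2ccccc2)[C@H](OCc2ccc(OC)cc2)[C@H]1OCc1ccc(OC)cc1 | intermediate
5 | (2R,3S,4R)-4-(benzyloxy)-2,3-bis[(4-methoxybenzyl)oxy]hex-5-enal | O=C[C@H](OCc1ccc(OC)cc1)[C@@H](OCc1ccc(OC)cc1)[C@H](OCc1ccccc1)C=C | intermediate
6 | (4S,5S,6R)-6-(benzyloxy)-4,5-bis[(4-methoxybenzyl)oxy]octa-1,7-dien-3-ol (both C3 epimers) | C=CC(O)[C@H](OCc1ccc(OC)cc1)[C@@H](OCc1ccc(OC)cc1)[C@H](OCc1ccccc1)C=C | intermediate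
7 | (4R,5S,6R)-6-(benzyloxy)-4,5-bis[(4-methoxybenzyl)oxy]octa-1,7-dien-3-one | C=CC(=O)[C@H](OCc1ccc(OC)cc1)[C@@H](OCc1ccc(OC)cc1)[C@H](OCc1ccccc1)C=C | intermediate
8 | (3S,4R,5S,6R)-6-(benzyloxy)-3-{[dimethyl(propan-2-yloxy)silyl]methyl}-4,5-bis[(4-methoxybenzyl)oxy]octa-1,7-dien-3-ol | C=C[C@@](O)(C[Si](C)(C)OC(C)C)[C@H](OCc1ccc(OC)cc1)[C@@H](OCc1ccc(OC)cc1)[C@H](OCc1ccccc1)C=C | intermediate
9 | (3R,4R,5S,6R)-6-(benzyloxy)-3-(hydroxymethyl)-4,5-bis[(4-methoxybenzyl)oxy]octa-1,7-dien-3-ol | C=C[C@@](O)(CO)[C@H](OCc1ccc(OC)cc1)[C@@H](OCc1ccc(OC)cc1)[C@H](OCc1ccccc1)C=C | intermediate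
10 | [(2R,3R,4S,5R)-5-(benzyloxy)-2-ethenyl-2-hydroxy-3,4-bis[(4-methoxybenzyl)oxy]hept-6-en-1-yl] benzoate | C=C[C@@](O)(COC(=O)c1ccccc1)[C@H](OCc1ccc(OC)cc1)[C@@H](OCc1ccc(OC)cc1)[C@H](OCc1ccccc1)C=C | intermediate
11 | [(2R,3R,4S,5R)-5-(benzyloxy)-2-ethenyl-3,4-bis[(4-methoxybenzyl)oxy]-2-[(triethylsilyl)oxy]hept-6-en-1-yl] benzoate | C=C[C@@](O[Si](CC)(CC)CC)(COC(=O)c1ccccc1)[C@H](OCc1ccc(OC)cc1)[C@@H](OCc1ccc(OC)cc1)[C@H](OCc1ccccc1)C=C | intermediate
12 | [(2R,3R,4R,5R)-5-(benzyloxy)-2-ethenyl-3,4-dihydroxy-2-[(triethylsilyl)oxy]hept-6-en-1-yl] benzoate | C=C[C@@](O[Si](CC)(CC)CC)(COC(=O)c1ccccc1)[C@H](O)[C@@H](O)[C@H](OCc1ccccc1)C=C | intermediate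
13 | [(2R,3R,4S,5R)-3,4-diacetoxy-5-(benzyloxy)-2-ethenyl-2-[(triethylsilyl)oxy]hept-6-en-1-yl] benzoate | C=C[C@@](O[Si](CC)(CC)CC)(COC(=O)c1ccccc1)[C@H](OC(C)=O)[C@@H](OC(C)=O)[C@H](OCc1ccccc1)C=C | intermediate
14 | [(2R,3R,4R,5S)-3,4-diacetoxy-5-(benzyloxy)-2-formyl-6-oxo-2-[(triethylsilyl)oxy]hexyl] benzoate | O=C[C@@](O[Si](CC)(CC)CC)(COC(=O)c1ccccc1)[C@H](OC(C)=O)[C@@H](OC(C)=O)[C@H](OCc1ccccc1)C=O | intermediate
15 | [(1S,2R,3S,4R,5S,6R)-2,3-diacetoxy-4-(benzyloxy)-5,6-dihydroxy-1-[(triethylsilyl)oxy]cyclohexyl]methyl benzoate | CC(=O)O[C@H]1[C@H](OCc2ccccc2)[C@@H](O)[C@@H](O)[C@@](O[Si](CC)(CC)CC)(COC(=O)c2ccccc2)[C@@H]1OC(C)=O | intermediate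
16 | 5,6-cyclic sulfite of 15 (cis-fused 1,3,2-dioxathiolane 2-oxide, mixture at sulfur, other centres as in 15) | CC(=O)O[C@H]1[C@H](OCc2ccccc2)[C@H]2OS(=O)O[C@H]2[C@@](O[Si](CC)(CC)CC)(COC(=O)c2ccccc2)[C@@H]1OC(C)=O | intermediate
17 | 5,6-cyclic sulfate of 15 (cis-fused 1,3,2-dioxathiolane 2,2-dioxide, other centres as in 15) | CC(=O)O[C@H]1[C@H](OCc2ccccc2)[C@H]2OS(=O)(=O)O[C@H]2[C@@](O[Si](CC)(CC)CC)(COC(=O)c2ccccc2)[C@@H]1OC(C)=O | intermediate
18 | tetrabutylammonium salt of the 5-O-sulfate of 19 | CC(=O)O[C@H]1[C@H](OCc2ccccc2)[C@@H](OS(=O)(=O)[O-])[C@@H]2O[C@]2(COC(=O)c2ccccc2)[C@@H]1OC(C)=O.CCCC[N+](CCCC)(CCCC)CCCC | intermediate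
19 | [(1S,2R,3S,4R,5R,6S)-2,3-diacetoxy-4-(benzyloxy)-5-hydroxy-7-oxabicyclo[4.1.0]heptan-1-yl]methyl benzoate | CC(=O)O[C@H]1[C@H](OCc2ccccc2)[C@@H](O)[C@@H]2O[C@]2(COC(=O)c2ccccc2)[C@@H]1OC(C)=O | intermediate
20 | [(1S,2R,3S,4R,5R,6S)-2,3-diacetoxy-4,5-dihydroxy-7-oxabicyclo[4.1.0]heptan-1-yl]methyl benzoate | CC(=O)O[C@H]1[C@H](O)[C@@H](O)[C@@H]2O[C@]2(COC(=O)c2ccccc2)[C@@H]1OC(C)=O | target

**Total step count:** 16. **Longest linear sequence:** 16 steps (from 1).

**Steps most likely to fail**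

1. Step 13 (pinacol cyclisation). The neopentyl, α-silyloxy aldehyde may be reduced further before it couples, with loss of an α-oxygen substituent or simple reduction to the alcohol, or the two carbonyls may couple without the cis/anti preference. Fallback: setting out from 13, ring-closing metathesis (second-generation Grubbs catalyst, CH2Cl2, 40 °C) gives the cyclohexene [(1R,4R,5S,6R)-5,6-diacetoxy-4-(benzyloxy)-1-[(triethylsilyl)oxy]cyclohex-2-en-1-yl]methyl benzoate F1. Syn-dihydroxylation (OsO4 cat., N-methylmorpholine N-oxide, acetone/H2O) from the face anti to both allylic oxygen substituents then comes back to the route at 15.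

2. Step 7 (chelation-controlled hydroxymethylation). The Grignard reagent may add in conjugate fashion to the vinyl ketone or trigger its oligomerisation, and chelation control may erode. Fallback: setting out from 5, lithium (trimethylsilyl)acetylide (THF, −78 °C) gives the propargylic alcohol F2 as an epimer mixture, and Dess–Martin oxidation gives the ynone F3. The same chelation-controlled addition of (i-PrO)Me2SiCH2MgCl then gives the tertiary carbinol F4. KF/KHCO3/H2O2 oxidises the C–Si bond and removes the alkynyl silyl group to give the alkynyl diol F5. Semi-hydrogenation (H2, Pd/CaCO3 poisoned with Pb(OAc)2, quinoline, EtOAc) comes back to the route at 9.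

3. Step 15 (oxirane closure and sulfate hydrolysis). Fluoride may attack the cyclic sulfate, an acyl group may migrate to the transient tertiary alkoxide, or the oxirane may open under acid during hydrolysis of the sulfate monoester. Fallback: setting out from 15, the equatorial C3 hydroxyl is silylated selectively (Et3SiCl, imidazole, DMF, 0 °C) to the bis-silyl ether F6. The remaining axial C4 hydroxyl is converted into the triflate F7 (Tf2O, pyridine, CH2Cl2, −20 °C). Bu4NF (THF, 0 °C) then removes both silyl groups so that the C5 alkoxide displaces the triflate with inversion, coming back to the route at 19 without any acidic step.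

**Further compounds**
F1 | step 13 | [(1R,4R,5S,6R)-5,6-diacetoxy-4-(benzyloxy)-1-[(triethylsilyl)oxy]cyclohex-2-en-1-yl]methyl benzoate | CC(=O)O[C@H]1[C@H](OCc2ccccc2)C=C[C@@](O[Si](CC)(CC)CC)(COC(=O)c2ccccc2)[C@@H]1OC(C)=O
F2 | step 7 | (4S,5S,6R)-6-(benzyloxy)-4,5-bis[(4-methoxybenzyl)oxy]-1-(trimethylsilyl)oct-7-en-1-yn-3-ol (both C3 epimers) | C[Si](C)(C)C#CC(O)[C@H](OCc1ccc(OC)cc1)[C@@H](OCc1ccc(OC)cc1)[C@H](OCc1ccccc1)C=C
F3 | step 7 | (4R,5S,6R)-6-(benzyloxy)-4,5-bis[(4-methoxybenzyl)oxy]-1-(trimethylsilyl)oct-7-en-1-yn-3-one | C[Si](C)(C)C#CC(=O)[C@H](OCc1ccc(OC)cc1)[C@@H](OCc1ccc(OC)cc1)[C@H](OCc1ccccc1)C=C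
F4 | step 7 | (3S,4R,5S,6R)-6-(benzyloxy)-3-{[dimethyl(propan-2-yloxy)silyl]methyl}-4,5-bis[(4-methoxybenzyl)oxy]-1-(trimethylsilyl)oct-7-en-1-yn-3-ol | C[Si](C)(C)C#C[C@@](O)(C[Si](C)(C)OC(C)C)[C@H](OCc1ccc(OC)cc1)[C@@H](OCc1ccc(OC)cc1)[C@H](OCc1ccccc1)C=C
F5 | step 7 | (3R,4R,5S,6R)-6-(benzyloxy)-3-(hydroxymethyl)-4,5-bis[(4-methoxybenzyl)oxy]oct-7-en-1-yn-3-ol | C#C[C@@](O)(CO)[C@H](OCc1ccc(OC)cc1)[C@@H](OCc1ccc(OC)cc1)[C@H](OCc1ccccc1)C=C
F6 | step 15 | 5-O-triethylsilyl ether of 15 (cyclohexane locants of 15, other centres unchanged) | CC(=O)O[C@H]1[C@H](OCc2ccccc2)[C@@H](O[Si](CC)(CC)CC)[C@@H](O)[C@@](O[Si](CC)(CC)CC)(COC(=O)c2ccccc2)[C@@H]1OC(C)=O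
F7 | step 15 | 6-O-trifluoromethanesulfonate of F6 | CC(=O)O[C@H]1[C@H](OCc2ccccc2)[C@@H](O[Si](CC)(CC)CC)[C@@H](OS(=O)(=O)C(F)(F)F)[C@@](O[Si](CC)(CC)CC)(COC(=O)c2ccccc2)[C@@H]1OC(C)=O
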